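**Route outline**

Retrosynthesis: the six benzyl ethers come off last; C2–H and C3–OH are then removed across ring C (back to a C2=C3 enol ether), the galloyl ester is cut at O3'–C(=O), ring C is opened at O1–C2, and the chain is cut at C3–C4 into a ring A salicylaldehyde and a ring B acetophenone.
Forward: rings A, B and the galloyl ring are bought; C3–C4 is made by Claisen–Schmidt condensation, the enone is saturated, ring C is closed at O1–C2 by cyclodehydration to a 2-aryl-4H-chromene, the gallate is put on the only free phenol (O3'), and only then is C2=C3 functionalised.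
Enabling feature: in ring C the H on C2 and the OH on C3 are cis (2-aryl and 3-OH trans) and C3 is beta to both O1 and the ring B aryl, which is what syn addition of H–B to the C2=C3 enol ether with boron on C3 leaves; the gallate sits on O3' and not on O3, so the ester can be in place before any stereocentre exists.
Stereochemistry: there is no stereocentre before the hydroboration; C2 and C3 arise together, trans through syn addition and retentive C–B oxidation, and (2R,3S) through the isopinocampheyl group of the borane made from (+)-α-pinene.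

Key step: step 9

Assumption: IpcBH2 is a stock solution in THF, freed beforehand from its crystalline TMEDA adduct; its sense of induction is taken over from 1-arylcycloalkenes (reagent from (+)-α-pinene gives 2R,3S), and if a model 4H-chromene showed the opposite sense, the reagent from (−)-α-pinene would be used with nothing else changed.

**Route**

Step 1
Reactants: 1 2,4,6-trihydroxybenzaldehyde
Product: 2 2,4-bis(benzyloxy)-6-hydroxybenzaldehyde
Conditions: BnBr (2.0 equiv), K2CO3 (2.0 equiv), DMF, 0 °C to rt
Reagents that add atoms: benzyl bromide, BrCc1ccccc1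
Why: Williamson etherification should take the para OH and one ortho OH, while the remaining ortho OH is held in a hydrogen bond to the formyl oxygen and is the least nucleophilic, as is usual for 2,4,6-trihydroxyphenyl carbonyl compounds.

Step 2
Reactants: 2 2,4-bis(benzyloxy)-6-hydroxybenzaldehyde
Product: 3 2,4-bis(benzyloxy)-6-(methoxymethoxy)benzaldehyde
Conditions: NaH (1.2 equiv), MOMCl (1.3 equiv), DMF, 0 °C to rt
Reagents that add atoms: chloromethyl methyl ether, COCCl
Why: O-alkylation of the fully deprotonated chelated phenol gives a base-stable MOM acetal, so the aldehyde is not deactivated as an ortho-phenoxide in the aldol step and the group can later be removed by acid without touching benzyl ethers.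

Step 3
Reactants: 4 3,4-dihydroxyacetophenone
Product: 5 4-(benzyloxy)-3-hydroxyacetophenone
Conditions: BnBr (1.0 equiv), K2CO3 (1.0 equiv), DMF, rt
Reagents that add atoms: benzyl bromide, BrCc1ccccc1
Why: one equivalent of weak base ionises only the more acidic 4-OH para to the acetyl group, so the Williamson alkylation should go there and leave the 3-OH free.

Step 4
Reactants: 3 2,4-bis(benzyloxy)-6-(methoxymethoxy)benzaldehyde; 5 4-(benzyloxy)-3-hydroxyacetophenone
Product: 6 (E)-3-[2,4-bis(benzyloxy)-6-(methoxymethoxy)phenyl]-1-[4-(benzyloxy)-3-hydroxyphenyl]prop-2-en-1-one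
Conditions: KOH (50% aq, excess), EtOH/THF, rt; then aq NH4Cl
Reagents that add atoms: none
Why: Claisen–Schmidt condensation of a methyl ketone enolate with a non-enolisable, fully O-protected aldehyde followed by E1cB dehydration should give the E-enone and join C3 to C4, the meta-phenoxide of 5 not hindering enolisation.

Step 5
Reactants: 6 (E)-3-[2,4-bis(benzyloxy)-6-(methoxymethoxy)phenyl]-1-[4-(benzyloxy)-3-hydroxyphenyl]prop-2-en-1-one
Product: 7 3-[2,4-bis(benzyloxy)-6-(methoxymethoxy)phenyl]-1-[4-(benzyloxy)-3-hydroxyphenyl]propan-1-one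
Conditions: H2 (1 atm), 10% Pd/C, Ph2S (cat.), EtOAc, rt
Reagents that add atoms: none
Why: hydrogenation over sulfide-poisoned Pd/C should saturate the conjugated C=C while the attenuated catalyst leaves aryl benzyl ethers, the aryl ketone and the MOM acetal alone.

Step 6
Reactants: 7 3-[2,4-bis(benzyloxy)-6-(methoxymethoxy)phenyl]-1-[4-(benzyloxy)-3-hydroxyphenyl]propan-1-one
Product: 8 3-[2,4-bis(benzyloxy)-6-hydroxyphenyl]-1-[4-(benzyloxy)-3-hydroxyphenyl]propan-1-one (in equilibrium with its cyclic hemiketal)
Conditions: conc. HCl (cat.), MeOH/THF, 50 °C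
Reagents that add atoms: none
Why: acid-catalysed acetal exchange passes the methoxymethyl group to methanol and frees the ring A phenol, benzyl ethers being stable to dilute methanolic HCl, and any cyclic methyl ketal formed on the side converges on the same chromene in step 7.

Step 7
Reactants: 8 3-[2,4-bis(benzyloxy)-6-hydroxyphenyl]-1-[4-(benzyloxy)-3-hydroxyphenyl]propan-1-one
Product: 9 2-(benzyloxy)-5-[5,7-bis(benzyloxy)-4H-chromen-2-yl]phenol
Conditions: p-TsOH·H2O (5 mol%), toluene (0.02 M), reflux, Dean–Stark; then Et3N
Reagents that add atoms: none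
Why: acid-catalysed cyclodehydration of a 2-hydroxydihydrochalcone, in which 6-exo-trig addition of the ring A phenol to the ketone gives the hemiketal and azeotropic loss of water gives the aryl-conjugated C2=C3 enol ether, closes ring C at O1–C2.

Step 8
Reactants: 9 2-(benzyloxy)-5-[5,7-bis(benzyloxy)-4H-chromen-2-yl]phenol; 10 3,4,5-tris(benzyloxy)benzoic acid
Product: 11 2-(benzyloxy)-5-[5,7-bis(benzyloxy)-4H-chromen-2-yl]phenyl 3,4,5-tris(benzyloxy)benzoate
Conditions: DCC (1.2 equiv), DMAP (0.2 equiv), CH2Cl2, 0 °C to rt
Reagents that add atoms: none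
Why: Steglich esterification should acylate the only free OH through DMAP-mediated acyl transfer under acid-free conditions that leave the acid-sensitive enol ether intact.

Step 9
Reactants: 11 2-(benzyloxy)-5-[5,7-bis(benzyloxy)-4H-chromen-2-yl]phenyl 3,4,5-tris(benzyloxy)benzoate
Product: 14 2-(benzyloxy)-5-[(2R,3S)-5,7-bis(benzyloxy)-3-hydroxychroman-2-yl]phenyl 3,4,5-tris(benzyloxy)benzoate, via C3 isopinocampheylborane adduct 12 (not isolated), via C3 diethyl boronate 13 (not isolated)
Conditions: IpcBH2 (from (+)-α-pinene, 1.3 equiv), THF, −25 °C; then MeCHO (excess), 0 °C to rt; then 30% H2O2, NaH2PO4/Na2HPO4 buffer (pH 7), THF, 0 °C to rt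
Reagents that add atoms: hydrogen peroxide, OO
Why: Proposed new method: the B–H bond of the chiral monoalkylborane should add across C2=C3 of the flat, achiral 4H-chromene through a concerted four-centre transition state, boron going to C3 (beta to both O1 and the ring B aryl, and the less substituted carbon) and hydrogen to C2 on the same face, after which acetaldehyde expels α-pinene to leave the diethyl boronate and buffered peroxide replaces boron by OH with retention. The closest known reactions are the hydroboration–oxidation of flav-2-enes to racemic 2,3-trans-flavan-3-ols and the asymmetric hydroboration of 1-arylcycloalkenes and cyclic enol ethers with isopinocampheylboranes. No ring closes in this step, ring C being already in place. C3 is controlled by the isopinocampheyl group on boron, which selects the alkene face (by analogy with 1-phenylcyclohexene the reagent from (+)-α-pinene should give 3S), and C2 follows as 2R because hydrogen is delivered syn to boron, so that aryl and OH end up trans. The step needs face selectivity, C3 regioselectivity and chemoselectivity over the aryl ester: the first rests on the reagent alone because the substrate has no stereocentre, the second on the reinforcing polarisation by O1 and the 2-aryl group, and the third on the low temperature, the electron-rich hindered tribenzyloxybenzoate and the base-free oxidation.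

Step 10
Reactants: 14 2-(benzyloxy)-5-[(2R,3S)-5,7-bis(benzyloxy)-3-hydroxychroman-2-yl]phenyl 3,4,5-tris(benzyloxy)benzoate
Product: 15 2-hydroxy-5-[(2R,3S)-3,5,7-trihydroxychroman-2-yl]phenyl 3,4,5-trihydroxybenzoate
Conditions: H2 (1 atm), Pd(OH)2/C, THF/EtOAc, rt, no base
Reagents that add atoms: none
Why: hydrogenolysis of the six aryl benzyl ethers over palladium in a neutral aprotic medium should free all phenols without touching the aryl ester or the two stereocentres, base being excluded throughout to avoid acyl shift from O3' to O4'.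

**Compound list**

1 | 2,4,6-trihydroxybenzaldehyde | O=Cc1c(O)cc(O)cc1O | starting material
2 | 2,4-bis(benzyloxy)-6-hydroxybenzaldehyde | O=Cc1c(O)cc(OCc2ccccc2)cc1OCc1ccccc1 | intermediate
3 | 2,4-bis(benzyloxy)-6-(methoxymethoxy)benzaldehyde | O=Cc1c(OCOC)cc(OCc2ccccc2)cc1OCc1ccccc1 | intermediate
4 | 3,4-dihydroxyacetophenone | CC(=O)c1ccc(O)c(O)c1 | starting material
5 | 4-(benzyloxy)-3-hydroxyacetophenone | CC(=O)c1ccc(OCc2ccccc2)c(O)c1 | intermediate
6 | (E)-3-[2,4-bis(benzyloxy)-6-(methoxymethoxy)phenyl]-1-[4-(benzyloxy)-3-hydroxyphenyl]prop-2-en-1-one | O=C(/C=C/c1c(OCOC)cc(OCc2ccccc2)cc1OCc1ccccc1)c1ccc(OCc2ccccc2)c(O)c1 | intermediate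
7 | 3-[2,4-bis(benzyloxy)-6-(methoxymethoxy)phenyl]-1-[4-(benzyloxy)-3-hydroxyphenyl]propan-1-one | O=C(CCc1c(OCOC)cc(OCc2ccccc2)cc1OCc1ccccc1)c1ccc(OCc2ccccc2)c(O)c1 | intermediate
8 | 3-[2,4-bis(benzyloxy)-6-hydroxyphenyl]-1-[4-(benzyloxy)-3-hydroxyphenyl]propan-1-one | O=C(CCc1c(O)cc(OCc2ccccc2)cc1OCc1ccccc1)c1ccc(OCc2ccccc2)c(O)c1 | intermediate
9 | 2-(benzyloxy)-5-[5,7-bis(benzyloxy)-4H-chromen-2-yl]phenol | Oc1cc(C2=CCc3c(OCc4ccccc4)cc(OCc4ccccc4)cc3O2)ccc1OCc1ccccc1 | intermediate
10 | 3,4,5-tris(benzyloxy)benzoic acid | OC(=O)c1cc(OCc2ccccc2)c(OCc2ccccc2)c(OCc2ccccc2)c1 | starting material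
11 | 2-(benzyloxy)-5-[5,7-bis(benzyloxy)-4H-chromen-2-yl]phenyl 3,4,5-tris(benzyloxy)benzoate | O=C(Oc1cc(C2=CCc3c(OCc4ccccc4)cc(OCc4ccccc4)cc3O2)ccc1OCc1ccccc1)c1cc(OCc2ccccc2)c(OCc2ccccc2)c(OCc2ccccc2)c1 | intermediate
12 | C3 isopinocampheylborane adduct: compound 14 with B(H)(isopinocampheyl) in place of the 3-OH, boron trans to the 2-aryl group, isopinocampheyl from (+)-α-pinene (shown as monomer) | O=C(Oc1cc([C@H]2Oc3cc(OCc4ccccc4)cc(OCc4ccccc4)c3C[C@@H]2B[C@@H]5C[C@@H]6C[C@@H](C6(C)C)[C@H]5C)ccc1OCc1ccccc1)c1cc(OCc2ccccc2)c(OCc2ccccc2)c(OCc2ccccc2)c1 | intermediate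
13 | C3 diethyl boronate: compound 14 with B(OEt)2 in place of the 3-OH, same spatial arrangement at C2 and C3 | O=C(Oc1cc([C@H]2Oc3cc(OCc4ccccc4)cc(OCc4ccccc4)c3C[C@@H]2B(OCC)OCC)ccc1OCc1ccccc1)c1cc(OCc2ccccc2)c(OCc2ccccc2)c(OCc2ccccc2)c1 | intermediate
14 | 2-(benzyloxy)-5-[(2R,3S)-5,7-bis(benzyloxy)-3-hydroxychroman-2-yl]phenyl 3,4,5-tris(benzyloxy)benzoate | O=C(Oc1cc([C@H]2Oc3cc(OCc4ccccc4)cc(OCc4ccccc4)c3C[C@@H]2O)ccc1OCc1ccccc1)c1cc(OCc2ccccc2)c(OCc2ccccc2)c(OCc2ccccc2)c1 | intermediate
15 | 2-hydroxy-5-[(2R,3S)-3,5,7-trihydroxychroman-2-yl]phenyl 3,4,5-trihydroxybenzoate | O=C(Oc1cc([C@H]2Oc3cc(O)cc(O)c3C[C@@H]2O)ccc1O)c1cc(O)c(O)c(O)c1 | target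

**Step count and risks**

Total step count: 10. Longest linear sequence: 9 steps (1 to 2 to 3 to 6 to 7 to 8 to 9 to 11 to 14 to 15; step 3 is the side branch).

Steps most likely to fail:

Step 9. The chiral borane may discriminate the two faces of this ring system poorly. A slow addition at low temperature may let reduction of the aryl ester compete. The C3 borane may also open ring C by beta-elimination toward O1. A partial selectivity might be raised by crystallising the intermediate dialkylborane or compound 14. The fallback sets out from 11 and uses known chemistry only. Hydroboration with BH3·THF (THF, 0 °C, short reaction time), a reaction known for flav-2-enes, followed by the same buffered peroxide oxidation, should give the racemic 2,3-trans alcohol. This is 14 together with its mirror image, the (2S,3R)-enantiomer of 14 F1. Preparative chromatography on a chiral stationary phase (cellulose tris(3,5-dimethylphenylcarbamate)) should then give 14, where the route is rejoined.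

Step 7. The 4H-chromene may disproportionate under acid, by hydride transfer to its own oxocarbenium ion, into a flavylium salt and a flavan. It may also dimerise, or the keto-phenol may resist dehydration. The fallback sets out from 2 and 5 and avoids the acid-catalysed dehydration of a neutral enol ether. Condensation of the two with HCl gas in EtOAc at 0 °C, the classical flavylium salt synthesis, should give 5,7-bis(benzyloxy)-2-[4-(benzyloxy)-3-hydroxyphenyl]chromenylium chloride F2. Reduction with LiAlH4 in THF (−78 to 0 °C), which is known to deliver hydride to C4 of flavylium salts, should then give 9, where the route is rejoined.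

Step 10. The galloyl group may shift from O3' to the newly freed O4' on the catalyst or in the medium, and the benzylic C2–O1 bond may be opened by hydrogenolysis. The fallback sets out from 14 and replaces the reductive cleavage on a metal surface by Lewis-acid dealkylation. BCl3 with pentamethylbenzene as benzyl cation scavenger in CH2Cl2 at −78 °C, quenched cold with methanol, should give 15 directly under acidic, base-free conditions. No new compound lies on the way.

**Further compounds**

F1 | step 9 | (2S,3R)-enantiomer of 14, 2-(benzyloxy)-5-[(2S,3R)-5,7-bis(benzyloxy)-3-hydroxychroman-2-yl]phenyl 3,4,5-tris(benzyloxy)benzoate | O=C(Oc1cc([C@@H]2Oc3cc(OCc4ccccc4)cc(OCc4ccccc4)c3C[C@H]2O)ccc1OCc1ccccc1)c1cc(OCc2ccccc2)c(OCc2ccccc2)c(OCc2ccccc2)c1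
F2 | step 7 | 5,7-bis(benzyloxy)-2-[4-(benzyloxy)-3-hydroxyphenyl]chromenylium chloride | [Cl-].Oc1cc(-c2ccc3c(OCc4ccccc4)cc(OCc4ccccc4)cc3[o+]2)ccc1OCc1ccccc1
F0 | step 10 | none | none
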